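**Retrosynthetic overview**
1. The only free phenol (4'-OH) is carried as a benzyl ether and unmasked last. All five OMe groups are bought in place.
2. Ring C (the pyranone, the only ring that is built) is opened at O1–C2 and its C2=C3 unsaturation removed: flavone ⇒ 2'-hydroxychalcone.
3. Key C–C bond (chalcone Cα=Cβ, later C3–C2): crossed aldol (Claisen–Schmidt) condensation of a ring A acetophenone with a ring B benzaldehyde.
4. The ring A fragment comes from 3,4,5-trimethoxyphenol by ortho C-acetylation. The ring B fragment comes from syringaldehyde by O-benzylation.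
5. Ring order: rings A and B are purchased, and ring C closes after the fragment union.

Assumption: the target SMILES has no stereocentre and no stereogenic double bond (achiral flavone), so there is no enantiomer to select. The racemic centres of the transient compounds 5 and 7 are erased within their own steps.

Step 1
Reactants: 1 3,4,5-trimethoxyphenol
Product: 2 1-(6-hydroxy-2,3,4-trimethoxyphenyl)ethan-1-one
Conditions: AcOH (3 equiv), BF3·OEt2 (4 equiv), 85 °C, 2.5 h; ice–water
Reagents that add atoms: acetic acid, CC(=O)O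
Why: Friedel–Crafts C-acylation of a very electron-rich phenol whose only two free ring positions are equivalent by symmetry and ortho to the OH, so one regioisomer forms, its chelated ketone resists a second acylation, and BF3 is too mild to cleave the aryl methyl ethers in this time.

Step 2
Reactants: 3 syringaldehyde (4-hydroxy-3,5-dimethoxybenzaldehyde)
Product: 4 4-(benzyloxy)-3,5-dimethoxybenzaldehyde
Conditions: BnBr (1.2 equiv), K2CO3 (2 equiv), DMF, 60 °C, 4 h
Reagents that add atoms: benzyl bromide, BrCc1ccccc1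
Why: Williamson ether synthesis (SN2 of the phenoxide on a benzylic bromide), which masks the phenol so that it cannot deactivate the aldehyde as a para-phenoxide in step 3 or be oxidised in step 4.

Step 3
Reactants: 2 1-(6-hydroxy-2,3,4-trimethoxyphenyl)ethan-1-one; 4 4-(benzyloxy)-3,5-dimethoxybenzaldehyde
Product: 6 (E)-3-[4-(benzyloxy)-3,5-dimethoxyphenyl]-1-(6-hydroxy-2,3,4-trimethoxyphenyl)prop-2-en-1-one, via racemic aldol adduct 5 (not isolated)
Conditions: KOH (50% aq, 10 equiv), EtOH, rt, 36–48 h; ice/2 M HCl to pH 3; recrystallise from EtOH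
Reagents that add atoms: none
Why: Claisen–Schmidt crossed aldol condensation, clean because 2 is the only enolisable partner and 4 the only aldehyde, while the carbinol centre of 5 forms as a racemate and is erased at once by E1cB loss of water to give the conjugated E alkene under thermodynamic control.

Step 4
Reactants: 6 (E)-3-[4-(benzyloxy)-3,5-dimethoxyphenyl]-1-(6-hydroxy-2,3,4-trimethoxyphenyl)prop-2-en-1-one
Product: 8 2-[4-(benzyloxy)-3,5-dimethoxyphenyl]-5,6,7-trimethoxy-4H-chromen-4-one, via racemic flavanone 7 (not isolated)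
Conditions: I2 (10 mol %), DMSO, 125 °C, 2–3 h
Reagents that add atoms: none
Why: Iodine-catalysed oxidative cyclisation of a 2'-hydroxychalcone, in which intramolecular oxa-Michael addition of the phenol closes ring C to flavanone 7 (racemic C2, of no consequence) and the I2/DMSO couple then dehydrogenates C2–C3 with DMSO as terminal oxidant, driven by formation of the aromatic pyranone.

Step 5
Reactants: 8 2-[4-(benzyloxy)-3,5-dimethoxyphenyl]-5,6,7-trimethoxy-4H-chromen-4-one
Product: 9 Ageconyflavone C (2-(4-hydroxy-3,5-dimethoxyphenyl)-5,6,7-trimethoxy-4H-chromen-4-one)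
Conditions: H2 (1 atm), 10% Pd/C (10 wt %), EtOAc–MeOH 1:1, rt, 3–6 h, stopped at full conversion
Reagents that add atoms: none
Why: Catalytic hydrogenolysis of the benzylic C–O bond is much faster at 1 atm and room temperature than reduction of the vinylogous-ester C2–C3 double bond and leaves the five aryl methyl ethers untouched, so only the 4'-OH is unveiled.

**Compound list**
1 | 3,4,5-trimethoxyphenol | COc1cc(O)cc(OC)c1OC | starting material
2 | 1-(6-hydroxy-2,3,4-trimethoxyphenyl)ethan-1-one | CC(=O)c1c(O)cc(OC)c(OC)c1OC | intermediate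
3 | syringaldehyde (4-hydroxy-3,5-dimethoxybenzaldehyde) | COc1cc(C=O)cc(OC)c1O | starting material
4 | 4-(benzyloxy)-3,5-dimethoxybenzaldehyde | COc1cc(C=O)cc(OC)c1OCc1ccccc1 | intermediate
5 | rac-3-[4-(benzyloxy)-3,5-dimethoxyphenyl]-3-hydroxy-1-(6-hydroxy-2,3,4-trimethoxyphenyl)propan-1-one (aldol adduct, racemic, not isolated) | COc1cc(C(O)CC(=O)c2c(O)cc(OC)c(OC)c2OC)cc(OC)c1OCc1ccccc1 | intermediate
6 | (E)-3-[4-(benzyloxy)-3,5-dimethoxyphenyl]-1-(6-hydroxy-2,3,4-trimethoxyphenyl)prop-2-en-1-one | COc1cc(/C=C/C(=O)c2c(O)cc(OC)c(OC)c2OC)cc(OC)c1OCc1ccccc1 | intermediate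
7 | rac-2-[4-(benzyloxy)-3,5-dimethoxyphenyl]-5,6,7-trimethoxychroman-4-one (flavanone, racemic, not isolated) | COc1cc(C2CC(=O)c3c(OC)c(OC)c(OC)cc3O2)cc(OC)c1OCc1ccccc1 | intermediate
8 | 2-[4-(benzyloxy)-3,5-dimethoxyphenyl]-5,6,7-trimethoxy-4H-chromen-4-one | COc1cc(-c2cc(=O)c3c(OC)c(OC)c(OC)cc3o2)cc(OC)c1OCc1ccccc1 | intermediate
9 | Ageconyflavone C, 2-(4-hydroxy-3,5-dimethoxyphenyl)-5,6,7-trimethoxy-4H-chromen-4-one (achiral) | COc1cc(-c2cc(=O)c3c(OC)c(OC)c(OC)cc3o2)cc(OC)c1O | target

**Totals**
Total step count: 5.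
Longest linear sequence: 4 steps (1 → 2 → 6 → 8 → 9, or equally 3 → 4 → 6 → 8 → 9).

**Three steps most likely to fail**

Step 4 (highest risk). At 125 °C the acid present in the iodine cycle may nick the peri 5-OMe or the benzyl ether, or the reaction may stall at the flavanone.
- The fallback sets out from 6 and comes back at 8.
- Ring closure and oxidation are separated and made iodine-free.
- 6 is isomerised with CH3CO2Na in refluxing EtOH to flavanone 7, which is now isolated and crystallised.
- 7 is then dehydrogenated with DDQ (2 equiv) in refluxing 1,4-dioxane, by hydride abstraction at C2 and loss of H-3, to give 8.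
- No compound outside the list arises (F0).

Step 3. The electron-rich, doubly ortho-flanked partners may condense slowly, with competing Cannizzaro loss of 4 or a chalcone/flavanone mixture.
- The fallback sets out from 2 and 4 and comes back at 8, bypassing 6 and step 4. The same C–C bond is made one oxidation level higher by an intermolecular Claisen-type acylation.
- 4 is oxidised (NaClO2, NaH2PO4, 2-methyl-2-butene, t-BuOH–H2O) to 4-(benzyloxy)-3,5-dimethoxybenzoic acid F1.
- F1 is converted with (COCl)2 and cat. DMF in CH2Cl2 into 4-(benzyloxy)-3,5-dimethoxybenzoyl chloride F2.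
- 2 is treated with LiN(SiMe3)2 (3.2 equiv) in THF at −78 °C and then with F2, warming to rt. This gives 1-[4-(benzyloxy)-3,5-dimethoxyphenyl]-3-(6-hydroxy-2,3,4-trimethoxyphenyl)propane-1,3-dione F3.
- F3 is cyclodehydrated with cat. p-TsOH in refluxing toluene (Dean–Stark) to 8.

Step 5. Sulfur or iodine traces carried over from step 4 can poison the Pd/C, and forcing the reaction risks saturating C2–C3.
- The fallback sets out from 3 (with 2 as partner) and comes back at 9. It exchanges the protecting-group strategy for one that needs no metal and no hydrogen.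
- 3 is treated with MOMCl and iPr2NEt in CH2Cl2 (0 °C to rt) to give 3,5-dimethoxy-4-(methoxymethoxy)benzaldehyde F4.
- F4 is condensed with 2 under the KOH/EtOH conditions, with a mild acid quench to pH 6, to give (E)-3-[3,5-dimethoxy-4-(methoxymethoxy)phenyl]-1-(6-hydroxy-2,3,4-trimethoxyphenyl)prop-2-en-1-one F5.
- F5 is closed with I2/DMSO to 2-[3,5-dimethoxy-4-(methoxymethoxy)phenyl]-5,6,7-trimethoxy-4H-chromen-4-one F6. Any acetal loss at this stage already gives 9.
- The acetal is removed with cat. HCl in MeOH at 50 °C to give 9.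

**Further compounds**
F0 | step 4 | none | none
F1 | step 3 | 4-(benzyloxy)-3,5-dimethoxybenzoic acid | COc1cc(C(=O)O)cc(OC)c1OCc1ccccc1
F2 | step 3 | 4-(benzyloxy)-3,5-dimethoxybenzoyl chloride | COc1cc(C(=O)Cl)cc(OC)c1OCc1ccccc1
F3 | step 3 | 1-[4-(benzyloxy)-3,5-dimethoxyphenyl]-3-(6-hydroxy-2,3,4-trimethoxyphenyl)propane-1,3-dione | COc1cc(C(=O)CC(=O)c2c(O)cc(OC)c(OC)c2OC)cc(OC)c1OCc1ccccc1
F4 | step 5 | 3,5-dimethoxy-4-(methoxymethoxy)benzaldehyde | COCOc1c(OC)cc(C=O)cc1OC
F5 | step 5 | (E)-3-[3,5-dimethoxy-4-(methoxymethoxy)phenyl]-1-(6-hydroxy-2,3,4-trimethoxyphenyl)prop-2-en-1-one | COCOc1c(OC)cc(/C=C/C(=O)c2c(O)cc(OC)c(OC)c2OC)cc1OC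
F6 | step 5 | 2-[3,5-dimethoxy-4-(methoxymethoxy)phenyl]-5,6,7-trimethoxy-4H-chromen-4-one | COCOc1c(OC)cc(-c2cc(=O)c3c(OC)c(OC)c(OC)cc3o2)cc1OC
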